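**Plan**
- Retrosynthetic cuts: first the lactone alkyl C–O bond O1–C5, with C5 rejoined to the benzylic carbon C7 of ring A as a cyclopropane (C4–C5–C7); then the aldol bond C3–C7'; then C3 (one-carbon homologation) and the cyclopropane (styrene + carbene).
- Enabling feature: C5 and the CH2 (C7) that carries ring A both sit on C4, so the ring oxygen and the electron-rich guaiacyl ring A are 1,3-related across C5–C4–C7. A C5–C7 bond therefore gives an arylcyclopropane whose benzylic bond can be opened at C5 by the carboxyl oxygen once ring A is oxidised by one electron.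
- Forward order: ring A styrene → cyclopropane ester (temporary ring) → Arndt–Eistert acid → Evans imide → syn aldol with the ring B aldehyde → silyl ether, auxiliary off → photoredox ring-opening lactonisation (the only ring of the target arises last) → desilylation.
- Stereochemistry: C4 from the bis(oxazoline)–copper cyclopropanation (carbene carbon; the aryl-bearing carbon is erased later, so cis and trans cyclopropanes converge). C3 and C7' from the Evans syn aldol of the acyclic Z-enolate, a relation the ring-locked lactone enolate does not favour. The key step touches no stereocentre.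
- Helpers (cyclopropane, oxazolidinone, TIPS and TBS groups) are all gone after steps 10–12.

Key step: step 11

Remark: Ar = 3-methoxy-4-(triisopropylsilyloxy)phenyl; lactone atoms are O1, C2 (C=O), C3, C4, C5; C7 is the benzylic CH2 on C4 (ring A) and C7' the carbinol carbon on C3 (ring B); the short-lived radical species of step 11 are described in its Why line and are not numbered as compounds.

**Step 1**
Reactants: 1 2-methoxy-4-vinylphenol
Product: 2 triisopropyl(2-methoxy-4-vinylphenoxy)silane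
Conditions: TIPSCl, imidazole, DMF, rt
Reagents that add atoms: triisopropylsilyl chloride, CC(C)[Si](Cl)(C(C)C)C(C)C
Why: Routine silylation of a phenol; the bulky aryl TIPS ether should survive the later hydroxide, hydroperoxide and boron steps and keeps ring A electron-rich for step 11.

**Step 2**
Reactants: 2 triisopropyl(2-methoxy-4-vinylphenoxy)silane; 3 ethyl diazoacetate
Product: 4 ethyl (1R,2R)-2-Ar-cyclopropane-1-carboxylate
Conditions: CuOTf·0.5C6H6 (1 mol %), 2,2'-(propane-2,2-diyl)bis[(4S)-4-tert-butyl-4,5-dihydro-1,3-oxazole] (1.2 mol %), CH2Cl2, rt, 3 added over 8 h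
Reagents that add atoms: none
Why: Enantioselective carbene cyclopropanation of a styrene with monovalent copper and a C2-symmetric bis(oxazoline); the ligand controls the face of the carbene carbon, so the ester-bearing carbon (future C4) should be R in the trans isomer that is isolated and equally in the minor cis isomer.

**Step 3**
Reactants: 4 ethyl (1R,2R)-2-Ar-cyclopropane-1-carboxylate
Product: 5 (1R,2R)-2-Ar-cyclopropane-1-carboxylic acid
Conditions: LiOH·H2O, THF/MeOH/H2O, 0 °C to rt; then 1 M HCl to pH 3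
Reagents that add atoms: lithium hydroxide, [Li+].[OH-]
Why: Ester saponification; acyl substitution is much faster than deprotonation of the cyclopropane C–H, so the ester-bearing centre should not epimerise.

**Step 4**
Reactants: 5 (1R,2R)-2-Ar-cyclopropane-1-carboxylic acid
Product: 7 2-diazo-1-[(1R,2R)-2-Ar-cyclopropyl]ethan-1-one, via mixed carbonic anhydride 6 (not isolated)
Conditions: i-BuOCOCl, N-methylmorpholine, THF, −15 °C; then CH2N2, Et2O, 0 °C to rt
Reagents that add atoms: diazomethane, C=[N+]=[N-]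
Why: First half of the Arndt–Eistert homologation (acylation of diazomethane by a mixed anhydride); base-buffered conditions avoid acid opening of the donor-substituted cyclopropane, and no stereocentre is touched.

**Step 5**
Reactants: 7 2-diazo-1-[(1R,2R)-2-Ar-cyclopropyl]ethan-1-one
Product: 9 2-[(1S,2R)-2-Ar-cyclopropyl]acetic acid, via ketene 8 (not isolated)
Conditions: PhCO2Ag (10 mol %), Et3N, THF/H2O (9:1), rt, dark
Reagents that add atoms: water, O
Why: Wolff rearrangement and hydration of the ketene; the cyclopropyl carbon migrates with retention, so the future C4 keeps its configuration (the descriptor changes from R to S only through the priority rules).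

**Step 6**
Reactants: 9 2-[(1S,2R)-2-Ar-cyclopropyl]acetic acid; 10 (S)-4-benzyl-1,3-oxazolidin-2-one
Product: 12 (S)-4-benzyl-3-{2-[(1S,2R)-2-Ar-cyclopropyl]acetyl}-1,3-oxazolidin-2-one, via mixed pivalic anhydride 11 (not isolated)
Conditions: t-BuCOCl, Et3N, THF, −20 °C; then 10, LiCl, −20 °C to rt
Reagents that add atoms: none
Why: N-acylation of the Evans auxiliary through a mixed pivalic anhydride with LiCl activation; mild and non-acidic, so the cyclopropane and the silyl ether are not at risk.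

**Step 7**
Reactants: 13 vanillin (4-hydroxy-3-methoxybenzaldehyde)
Product: 14 3-methoxy-4-(triisopropylsilyloxy)benzaldehyde
Conditions: TIPSCl, imidazole, DMF, rt
Reagents that add atoms: triisopropylsilyl chloride, CC(C)[Si](Cl)(C(C)C)C(C)C
Why: Routine phenol silylation, giving the ring B aldehyde with the same protecting group as ring A so that one final operation frees both phenols.

**Step 8**
Reactants: 12 (S)-4-benzyl-3-{2-[(1S,2R)-2-Ar-cyclopropyl]acetyl}-1,3-oxazolidin-2-one; 14 3-methoxy-4-(triisopropylsilyloxy)benzaldehyde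
Product: 17 (4S)-4-benzyl-3-{(2S,3S)-3-hydroxy-2-[(1R,2R)-2-Ar-cyclopropyl]-3-Ar-propanoyl}-1,3-oxazolidin-2-one, via dibutylboron Z-enolate 15 (not isolated), via dibutylboron aldolate 16 (not isolated)
Conditions: Bu2BOTf, i-Pr2NEt, CH2Cl2, 0 °C; 14, −78 to 0 °C; then pH 7 phosphate buffer, MeOH, 30% H2O2, 0 °C
Reagents that add atoms: none
Why: Evans syn aldol; the dibutylboron Z-enolate reacts through a Zimmerman–Traxler chair with the auxiliary carbonyl turned away, and the (S)-benzyl group should direct the aryl aldehyde to the face that gives the (2S,3S) "Evans syn" adduct (C3 and C7' of the target), with the auxiliary expected to override the remote cyclopropane centre.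

**Step 9**
Reactants: 17 (4S)-4-benzyl-3-{(2S,3S)-3-hydroxy-2-[(1R,2R)-2-Ar-cyclopropyl]-3-Ar-propanoyl}-1,3-oxazolidin-2-one
Product: 18 (4S)-4-benzyl-3-{(2S,3S)-3-[(tert-butyldimethylsilyl)oxy]-2-[(1R,2R)-2-Ar-cyclopropyl]-3-Ar-propanoyl}-1,3-oxazolidin-2-one
Conditions: TBSOTf, 2,6-lutidine, CH2Cl2, 0 °C
Reagents that add atoms: tert-butyldimethylsilyl triflate, CC(C)(C)[Si](C)(C)OS(=O)(=O)C(F)(F)F
Why: Silylation of the hindered benzylic alcohol with a silyl triflate and a hindered base; it removes the hydroxyl that would otherwise compete as a nucleophile in step 11 (tetrahydrofuran formation) and blocks retro-aldol cleavage.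

**Step 10**
Reactants: 18 (4S)-4-benzyl-3-{(2S,3S)-3-[(tert-butyldimethylsilyl)oxy]-2-[(1R,2R)-2-Ar-cyclopropyl]-3-Ar-propanoyl}-1,3-oxazolidin-2-one
Product: 20 (2S,3S)-3-[(tert-butyldimethylsilyl)oxy]-2-[(1R,2R)-2-Ar-cyclopropyl]-3-Ar-propanoic acid, via peroxy acid 19 (not isolated)
Conditions: LiOH·H2O, 30% H2O2, THF/H2O (3:1), 0 °C; then aq. Na2SO3; then 1 M HCl to pH 3
Reagents that add atoms: lithium hydroperoxide (from LiOH and H2O2), [Li+].[O-]O
Why: Hydroperoxide cleavage of an N-acyloxazolidinone; the small, weakly basic hydroperoxide anion attacks the exocyclic carbonyl selectively, the peroxy acid is reduced by sulfite, and C3 should not epimerise at 0 °C.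

**Step 11**
Reactants: 20 (2S,3S)-3-[(tert-butyldimethylsilyl)oxy]-2-[(1R,2R)-2-Ar-cyclopropyl]-3-Ar-propanoic acid
Product: 21 (3S,4R)-3-{(S)-[(tert-butyldimethylsilyl)oxy](Ar)methyl}-4-(Ar-methyl)oxolan-2-one
Conditions: 9-mesityl-3,6-di-tert-butyl-10-phenylacridinium tetrafluoroborate (5 mol %), PhSSPh (10 mol %), 2,6-lutidine (10 mol %), 1,2-dichloroethane (0.05 M), 450 nm LEDs, N2, rt
Reagents that add atoms: none
Why: Proposed new method: the excited acridinium oxidises ring A (the cyclopropyl-conjugated arene, expected to be the more easily oxidised of the two) to a radical cation in which the benzylic C5–C7 cyclopropane bond is a weakened one-electron bond; the carboxyl oxygen attacks C5 with displacement of C7 (three-electron SN2), which closes the lactone by forming O1–C5 and leaves a benzylic radical at C7 that takes a hydrogen atom from PhSH (formed from PhSSPh), the thiyl radical being reduced by the acridine radical and protonated, so the process is redox-neutral and adds no atoms. The closest known reaction types are the acridinium/thiol anti-Markovnikov hydroacyloxylation of alkenes and the photoredox nucleophilic ring-opening 1,3-hydrofunctionalisation of arylcyclopropanes by intermolecular oxygen and nitrogen nucleophiles; the intramolecular closure onto the unsubstituted cyclopropane carbon is the new element. The closure is formally 5-exo-tet at C5 (C7 leaves the new ring) but has the geometry of an endo-mode opening of a three-membered ring, as in the conversion of 3,4-epoxy acids into 3-hydroxy-γ-lactones. No stereocentre is formed: C3, C4 and C7' are not touched, C5 and C7 become CH2 groups, and the 3,4-trans lactone follows from the configurations set in steps 2 and 8. The step needs attack at C5 and not at C4 (which would give a β-lactone with inversion at C4): the strain of the four-membered transition state and the electron-poor α-carboxyalkyl substituent on C4 should secure this, the silyl ether on O7' removes the competing hydroxyl nucleophile, and the substoichiometric base keeps carboxylate oxidation (decarboxylation) low.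

**Step 12**
Reactants: 21 (3S,4R)-3-{(S)-[(tert-butyldimethylsilyl)oxy](Ar)methyl}-4-(Ar-methyl)oxolan-2-one
Product: 22 (3S,4R)-3-[(S)-hydroxy(4-hydroxy-3-methoxyphenyl)methyl]-4-(4-hydroxy-3-methoxybenzyl)oxolan-2-one
Conditions: Bu4NF, AcOH (1:1, 5 equiv), THF, 0 °C to rt
Reagents that add atoms: none
Why: Fluoride cleavage of the two aryl TIPS ethers and the benzylic TBS ether in one operation; the acetic acid buffer keeps phenoxide and alkoxide concentrations low, which should suppress retro-aldol cleavage, β-elimination and quinone methide formation.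

**Compound list**
1 | 2-methoxy-4-vinylphenol | C=Cc1ccc(O)c(OC)c1 | starting material
2 | triisopropyl(2-methoxy-4-vinylphenoxy)silane | C=Cc1ccc(O[Si](C(C)C)(C(C)C)C(C)C)c(OC)c1 | intermediate
3 | ethyl diazoacetate | CCOC(=O)C=[N+]=[N-] | starting material
4 | ethyl (1R,2R)-2-[3-methoxy-4-(triisopropylsilyloxy)phenyl]cyclopropane-1-carboxylate | CCOC(=O)[C@@H]1C[C@H]1c1ccc(O[Si](C(C)C)(C(C)C)C(C)C)c(OC)c1 | intermediate
5 | (1R,2R)-2-[3-methoxy-4-(triisopropylsilyloxy)phenyl]cyclopropane-1-carboxylic acid | OC(=O)[C@@H]1C[C@H]1c1ccc(O[Si](C(C)C)(C(C)C)C(C)C)c(OC)c1 | intermediate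
6 | isobutyl carbonic anhydride of 5 | CC(C)COC(=O)OC(=O)[C@@H]1C[C@H]1c1ccc(O[Si](C(C)C)(C(C)C)C(C)C)c(OC)c1 | intermediate
7 | 2-diazo-1-[(1R,2R)-2-Ar-cyclopropyl]ethan-1-one | [N-]=[N+]=CC(=O)[C@@H]1C[C@H]1c1ccc(O[Si](C(C)C)(C(C)C)C(C)C)c(OC)c1 | intermediate
8 | 2-[(1R,2R)-2-Ar-cyclopropyl]ethen-1-one (ketene) | O=C=C[C@@H]1C[C@H]1c1ccc(O[Si](C(C)C)(C(C)C)C(C)C)c(OC)c1 | intermediate
9 | 2-[(1S,2R)-2-Ar-cyclopropyl]acetic acid | OC(=O)C[C@@H]1C[C@H]1c1ccc(O[Si](C(C)C)(C(C)C)C(C)C)c(OC)c1 | intermediate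
10 | (S)-4-benzyl-1,3-oxazolidin-2-one | O=C1N[C@@H](Cc2ccccc2)CO1 | starting material
11 | pivalic anhydride of 9 | CC(C)(C)C(=O)OC(=O)C[C@@H]1C[C@H]1c1ccc(O[Si](C(C)C)(C(C)C)C(C)C)c(OC)c1 | intermediate
12 | (S)-4-benzyl-3-{2-[(1S,2R)-2-Ar-cyclopropyl]acetyl}-1,3-oxazolidin-2-one | O=C(C[C@@H]1C[C@H]1c1ccc(O[Si](C(C)C)(C(C)C)C(C)C)c(OC)c1)N1[C@@H](Cc2ccccc2)COC1=O | intermediate
13 | vanillin | O=Cc1ccc(O)c(OC)c1 | starting material
14 | 3-methoxy-4-(triisopropylsilyloxy)benzaldehyde | O=Cc1ccc(O[Si](C(C)C)(C(C)C)C(C)C)c(OC)c1 | intermediate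
15 | dibutylboron Z-enolate of 12 | CCCCB(CCCC)O/C(=C\[C@@H]1C[C@H]1c1ccc(O[Si](C(C)C)(C(C)C)C(C)C)c(OC)c1)N1[C@@H](Cc2ccccc2)COC1=O | intermediate
16 | dibutylboron aldolate of 17 | CCCCB(CCCC)O[C@H](c1ccc(O[Si](C(C)C)(C(C)C)C(C)C)c(OC)c1)[C@H]([C@@H]1C[C@H]1c1ccc(O[Si](C(C)C)(C(C)C)C(C)C)c(OC)c1)C(=O)N1[C@@H](Cc2ccccc2)COC1=O | intermediate
17 | (4S)-4-benzyl-3-{(2S,3S)-3-hydroxy-2-[(1R,2R)-2-Ar-cyclopropyl]-3-Ar-propanoyl}-1,3-oxazolidin-2-one | O=C([C@@H]([C@@H]1C[C@H]1c1ccc(O[Si](C(C)C)(C(C)C)C(C)C)c(OC)c1)[C@H](O)c1ccc(O[Si](C(C)C)(C(C)C)C(C)C)c(OC)c1)N1[C@@H](Cc2ccccc2)COC1=O | intermediate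
18 | (4S)-4-benzyl-3-{(2S,3S)-3-[(tert-butyldimethylsilyl)oxy]-2-[(1R,2R)-2-Ar-cyclopropyl]-3-Ar-propanoyl}-1,3-oxazolidin-2-one | O=C([C@@H]([C@@H]1C[C@H]1c1ccc(O[Si](C(C)C)(C(C)C)C(C)C)c(OC)c1)[C@H](O[Si](C)(C)C(C)(C)C)c1ccc(O[Si](C(C)C)(C(C)C)C(C)C)c(OC)c1)N1[C@@H](Cc2ccccc2)COC1=O | intermediate
19 | (2S,3S)-3-[(tert-butyldimethylsilyl)oxy]-2-[(1R,2R)-2-Ar-cyclopropyl]-3-Ar-propaneperoxoic acid | OOC(=O)[C@@H]([C@@H]1C[C@H]1c1ccc(O[Si](C(C)C)(C(C)C)C(C)C)c(OC)c1)[C@H](O[Si](C)(C)C(C)(C)C)c1ccc(O[Si](C(C)C)(C(C)C)C(C)C)c(OC)c1 | intermediate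
20 | (2S,3S)-3-[(tert-butyldimethylsilyl)oxy]-2-[(1R,2R)-2-Ar-cyclopropyl]-3-Ar-propanoic acid | OC(=O)[C@@H]([C@@H]1C[C@H]1c1ccc(O[Si](C(C)C)(C(C)C)C(C)C)c(OC)c1)[C@H](O[Si](C)(C)C(C)(C)C)c1ccc(O[Si](C(C)C)(C(C)C)C(C)C)c(OC)c1 | intermediate
21 | (3S,4R)-3-{(S)-[(tert-butyldimethylsilyl)oxy](Ar)methyl}-4-(Ar-methyl)oxolan-2-one | COc1cc(C[C@H]2COC(=O)[C@@H]2[C@H](O[Si](C)(C)C(C)(C)C)c2ccc(O[Si](C(C)C)(C(C)C)C(C)C)c(OC)c2)ccc1O[Si](C(C)C)(C(C)C)C(C)C | intermediate
22 | (3S,4R)-3-[(S)-hydroxy(4-hydroxy-3-methoxyphenyl)methyl]-4-(4-hydroxy-3-methoxybenzyl)oxolan-2-one | COc1cc(C[C@H]2COC(=O)[C@@H]2[C@H](O)c2ccc(O)c(OC)c2)ccc1O | target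

**Step count**
Total: 12 steps. Longest linear sequence: 11 steps (steps 1–6 and 8–12 from compound 1; step 7 is the side branch).

**Steps most likely to fail, with fallbacks**

1. Step 11 (the proposed method). The nucleophilic opening may take the wrong course: closure at the substituted carbon C4 to a four-membered lactone, capture of the radical cation by adventitious nucleophiles, or oxidation of ring B or of the carboxylate followed by fragmentation or decarboxylation. The fallback uses known chemistry only: the lactone is closed at the acyl C–O bond and C7' is set by oxidation and chelation-controlled reduction. It sets out from 14 and 10 and comes back to the route at 22.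
 - 14 is condensed reductively with Meldrum's acid in HCO2H/Et3N to 5-(Ar-methyl)-2,2-dimethyl-1,3-dioxane-4,6-dione F1, which on heating in the same pot loses acetone and CO2 to give 3-Ar-propanoic acid F2.
 - Acylation of 10 (t-BuCOCl, Et3N, LiCl) gives (S)-4-benzyl-3-(3-Ar-propanoyl)-1,3-oxazolidin-2-one F3.
 - Evans alkylation (NaN(SiMe3)2, THF, −78 °C, tert-butyl bromoacetate) should give tert-butyl (3R)-4-[(4S)-4-benzyl-2-oxo-1,3-oxazolidin-3-yl]-3-(Ar-methyl)-4-oxobutanoate F4.
 - LiBH4 (THF, 0 °C) removes the auxiliary to give tert-butyl (3R)-3-(hydroxymethyl)-4-Ar-butanoate F5, and TsOH in toluene closes (R)-4-(Ar-methyl)oxolan-2-one F6.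
 - The lithium enolate of F6 (LiN(SiMe3)2, THF, −78 °C) and 14 give the 3,4-trans aldol as a mixture at the carbinol carbon, (3S,4R)-3-[hydroxy(Ar)methyl]-4-(Ar-methyl)oxolan-2-one F7.
 - Dess–Martin periodinane gives the keto lactone (3S,4R)-3-(Ar-carbonyl)-4-(Ar-methyl)oxolan-2-one F8.
 - Zn(BH4)2 (Et2O, −20 °C), acting on the zinc chelate of the two carbonyl groups, should give the syn alcohol (3S,4R)-3-[(S)-hydroxy(Ar)methyl]-4-(Ar-methyl)oxolan-2-one F9.
 - Bu4NF/AcOH then gives 22.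

2. Step 10. Attack of hydroperoxide on the hindered α-branched, β-silyloxy imide may be slow, may open the oxazolidinone ring, or may be accompanied by loss of an aryl silyl ether. The fallback changes the order so that the unhindered free aldol is hydrolysed. It sets out from 17 and comes back at 20. LiOH/H2O2 on 17 gives (2S,3S)-3-hydroxy-2-[(1R,2R)-2-Ar-cyclopropyl]-3-Ar-propanoic acid F10. Excess TBSOTf/2,6-lutidine gives tert-butyldimethylsilyl (2S,3S)-3-[(tert-butyldimethylsilyl)oxy]-2-[(1R,2R)-2-Ar-cyclopropyl]-3-Ar-propanoate F11, whose silyl ester alone is hydrolysed on brief treatment with K2CO3 in aqueous MeOH to give 20.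

3. Step 2. Facial control at the carbene carbon may be insufficient with this electron-rich styrene, or carbene dimerisation and styrene polymerisation may consume the reagents. The fallback replaces the carbene route by a directed asymmetric Simmons–Smith reaction. It sets out from 14 and comes back at 5.
 - Wittig olefination of 14 with Ph3P=CHCO2Et gives ethyl (E)-3-Ar-prop-2-enoate F12.
 - i-Bu2AlH (CH2Cl2, −78 °C) gives (E)-3-Ar-prop-2-en-1-ol F13.
 - Charette cyclopropanation (Et2Zn, CH2I2, (4S,5S)-2-butyl-N,N,N',N'-tetramethyl-1,3,2-dioxaborolane-4,5-dicarboxamide, CH2Cl2, 0 °C) should give [(1R,2R)-2-Ar-cyclopropyl]methanol F14.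
 - Oxidation with 2,2,6,6-tetramethylpiperidin-1-oxyl and PhI(OAc)2 in MeCN/H2O gives 5.

**Further compounds**
F1 | step 11 | 5-[3-methoxy-4-(triisopropylsilyloxy)benzyl]-2,2-dimethyl-1,3-dioxane-4,6-dione | CC1(C)OC(=O)C(Cc2ccc(O[Si](C(C)C)(C(C)C)C(C)C)c(OC)c2)C(=O)O1
F2 | step 11 | 3-[3-methoxy-4-(triisopropylsilyloxy)phenyl]propanoic acid | OC(=O)CCc1ccc(O[Si](C(C)C)(C(C)C)C(C)C)c(OC)c1
F3 | step 11 | (S)-4-benzyl-3-(3-Ar-propanoyl)-1,3-oxazolidin-2-one | O=C(CCc1ccc(O[Si](C(C)C)(C(C)C)C(C)C)c(OC)c1)N1[C@@H](Cc2ccccc2)COC1=O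
F4 | step 11 | tert-butyl (3R)-4-[(4S)-4-benzyl-2-oxo-1,3-oxazolidin-3-yl]-3-(Ar-methyl)-4-oxobutanoate | CC(C)(C)OC(=O)C[C@@H](Cc1ccc(O[Si](C(C)C)(C(C)C)C(C)C)c(OC)c1)C(=O)N1[C@@H](Cc2ccccc2)COC1=O
F5 | step 11 | tert-butyl (3R)-3-(hydroxymethyl)-4-Ar-butanoate | CC(C)(C)OC(=O)C[C@@H](Cc1ccc(O[Si](C(C)C)(C(C)C)C(C)C)c(OC)c1)CO
F6 | step 11 | (R)-4-(Ar-methyl)oxolan-2-one | O=C1C[C@@H](Cc2ccc(O[Si](C(C)C)(C(C)C)C(C)C)c(OC)c2)CO1
F7 | step 11 | (3S,4R)-3-[hydroxy(Ar)methyl]-4-(Ar-methyl)oxolan-2-one, both carbinol epimers | COc1cc(C[C@H]2COC(=O)[C@@H]2C(O)c2ccc(O[Si](C(C)C)(C(C)C)C(C)C)c(OC)c2)ccc1O[Si](C(C)C)(C(C)C)C(C)C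
F8 | step 11 | (3S,4R)-3-(Ar-carbonyl)-4-(Ar-methyl)oxolan-2-one | COc1cc(C[C@H]2COC(=O)[C@@H]2C(=O)c2ccc(O[Si](C(C)C)(C(C)C)C(C)C)c(OC)c2)ccc1O[Si](C(C)C)(C(C)C)C(C)C
F9 | step 11 | (3S,4R)-3-[(S)-hydroxy(Ar)methyl]-4-(Ar-methyl)oxolan-2-one | COc1cc(C[C@H]2COC(=O)[C@@H]2[C@H](O)c2ccc(O[Si](C(C)C)(C(C)C)C(C)C)c(OC)c2)ccc1O[Si](C(C)C)(C(C)C)C(C)C
F10 | step 10 | (2S,3S)-3-hydroxy-2-[(1R,2R)-2-Ar-cyclopropyl]-3-Ar-propanoic acid | OC(=O)[C@@H]([C@@H]1C[C@H]1c1ccc(O[Si](C(C)C)(C(C)C)C(C)C)c(OC)c1)[C@H](O)c1ccc(O[Si](C(C)C)(C(C)C)C(C)C)c(OC)c1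
F11 | step 10 | tert-butyldimethylsilyl (2S,3S)-3-[(tert-butyldimethylsilyl)oxy]-2-[(1R,2R)-2-Ar-cyclopropyl]-3-Ar-propanoate | CC(C)(C)[Si](C)(C)OC(=O)[C@@H]([C@@H]1C[C@H]1c1ccc(O[Si](C(C)C)(C(C)C)C(C)C)c(OC)c1)[C@H](O[Si](C)(C)C(C)(C)C)c1ccc(O[Si](C(C)C)(C(C)C)C(C)C)c(OC)c1
F12 | step 2 | ethyl (E)-3-Ar-prop-2-enoate | CCOC(=O)/C=C/c1ccc(O[Si](C(C)C)(C(C)C)C(C)C)c(OC)c1
F13 | step 2 | (E)-3-Ar-prop-2-en-1-ol | OC/C=C/c1ccc(O[Si](C(C)C)(C(C)C)C(C)C)c(OC)c1
F14 | step 2 | [(1R,2R)-2-Ar-cyclopropyl]methanol | OC[C@@H]1C[C@H]1c1ccc(O[Si](C(C)C)(C(C)C)C(C)C)c(OC)c1
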